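**Retrosynthetic overview**
- Target ⇐ 6β,7β-diol (last step: MnO2 oxidation of the allylic C7–OH) ⇐ C12 aldehyde. The side chain comes from a Nozaki–Hiyama–Kishi coupling, a hydroxyl-directed epoxidation, a Mitsunobu inversion that installs the C12 tiglate, and a carboxylate epoxide opening that forms the lactone ring (last ring).
- Decalin: C1–OH and C10–H come from a Δ1(10) alkene (α-epoxide, then Cp2TiCl opening). C9 and C8=C17 come from a 1,4-addition/Mannich sequence on a linear dienone. Ring B (second ring) comes from a Wacker oxidation and a C8–C9 aldol condensation.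
- Key disconnection, ring A (first ring): a one-flask [3+3] union from an acyclic enol ether of pentane-2,4-dione, in which a Claisen rearrangement makes C5–C10 and a dianion allylation makes C2–C3.
- Enabling feature: in ring A, C4 with its exocyclic C18H2 is a trimethylenemethane-type carbon with arms C3, C18 and the quaternary C5. C2–C1(=O)–C10, with C10 bearing C9 (acetyl carbon, C20 its methyl), is a pentane-2,4-dione unit. O-allyl transposition therefore gives C5–C10 and leaves C4=C18, and the remaining symmetric 2-substituted allyl chloride can only close ring A at C2.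

Key step: step 5

Remark: locants are those of the clerodane skeleton of the target (ring A: C1–C5, C10; ring B: C5–C10; C17 and C18 are the exocyclic CH2 on C8 and C4; C19 and C20 are the methyls on C5 and C9; C11–C16 is the side chain); β is the face of C19; the 6β (equatorial, hydrogen-bonded) α-ketol is assumed to be the more stable C6 epimer.

Step 1
Reactants: 1 but-2-yn-1-ol; 2 (chloromethyl)(isopropoxy)dimethylsilane; 3 allyl bromide
Product: 6 2-[(isopropoxydimethylsilyl)methyl]-3-methylhexa-2,5-dien-1-ol (CH2OH cis to the allyl group), via Grignard reagent 4 (not isolated), via alkenylmagnesium chelate 5 (not isolated)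
Conditions: 2, Mg, THF, 40 °C; 1, EtMgBr (1.0 equiv), THF, 0 °C; add 4 (1.5 equiv), CuI (10 mol %), 0 °C to rt; then 3, 0 °C to rt; aq NH4Cl
Reagents that add atoms: none
Why: Copper-catalysed anti-carbomagnesiation of the propargylic alkoxide should place the silylmethyl group on the carbinol-bearing alkyne carbon through the five-membered chelate 5, and allylation of the C–Mg bond with retention fixes the tetrasubstituted alkene geometry.

Step 2
Reactants: 6; 7 (E)-4-methoxypent-3-en-2-one
Product: 8 (E)-4-{2-[(isopropoxydimethylsilyl)methyl]-3-methylhexa-2,5-dienyloxy}pent-3-en-2-one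
Conditions: 7 (3 equiv), pyridinium p-toluenesulfonate (5 mol %), toluene, 35 °C, 80 mbar
Reagents that add atoms: none
Why: Acid-catalysed vinylogous transesterification (addition–elimination at the β-carbon of the vinylogous ester) is driven by removal of methanol and is run below 40 °C so that no [3,3] shift occurs yet.

Step 3
Reactants: 8
Product: 9 (E)-4-[2-(hydroxymethyl)-3-methylhexa-2,5-dienyloxy]pent-3-en-2-one
Conditions: KF, KHCO3, 30 % aq H2O2, THF/MeOH, rt
Reagents that add atoms: hydrogen peroxide, OO
Why: Tamao oxidation converts the alkoxysilyl C–Si bond into C–OH with retention and without allylic transposition, and the electron-rich vinylogous ester should not be epoxidised by buffered peroxide.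

Step 4
Reactants: 9
Product: 10 (E)-4-[2-(chloromethyl)-3-methylhexa-2,5-dienyloxy]pent-3-en-2-one (CH2O arm cis to the allyl group)
Conditions: PPh3, N-chlorosuccinimide, CH2Cl2, −20 °C to rt
Reagents that add atoms: N-chlorosuccinimide, O=C1CCC(=O)N1Cl
Why: Appel-type chlorination (SN2 on the alkoxyphosphonium salt) of the primary allylic alcohol gives the allylic chloride that later serves as the C3 electrophile.

Step 5
Reactants: 10
Product: 13 (S)-2-acetyl-3-allyl-3-methyl-4-methylenecyclohexan-1-one (ring A; C10 enolised), via Claisen diketone 11 (not isolated), via dilithium dianion 12 (not isolated)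
Conditions: chiral C2-symmetric guanidinium tetraarylborate hydrogen-bond donor (20 mol %), hexanes, 40 °C; then THF, LiN(iPr)2 (2.3 equiv), −78 to 0 °C; aq NH4Cl
Reagents that add atoms: none
Why: Proposed new method: the hydrogen-bond donor binds the ether and carbonyl oxygens of the vinylogous ester in 10 and lowers the barrier of a chair-like [3,3] sigmatropic (Claisen) shift in which the enol-ether carbon C10 bonds to the fully substituted alkene carbon C5 while O–C18 breaks, so that C4=C18 appears as the exocyclic methylene and 11 is a 3-substituted pentane-2,4-dione; LiN(iPr)2 then removes the C10 proton and one acetyl proton, and the terminal carbanion of 12 displaces the allylic chloride at C3 (6-exo-tet, equivalent to the SN2′ mode at C18) to close ring A. The closest known reaction types are the guanidinium-catalysed enantioselective Claisen rearrangement of O-allyl β-keto ester enol ethers and the γ-alkylation of β-diketone dianions with allylic halides; new are the β-diketone-derived substrate, the tetrasubstituted allyl terminus and the coupling of both events in one flask. C5, the only lasting stereocentre, is set by the catalyst-selected face of the vinyl ether, relayed through the chair transition state and the fixed geometry of the C4=C5 alkene (the antipodal catalyst is taken if the sense is the opposite), whereas C10 is an enolisable β-diketone carbon and is set later (step 15). The step needs [3,3] over ionisation and [1,3] recombination at C18, which concerted hydrogen-bond catalysis should secure, and C- over O-alkylation, which the far more nucleophilic terminal dianion carbon and ring size (six against four for the central carbon) should secure; the two acetyl groups are equivalent, so either one gives 13.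

Step 6
Reactants: 13
Product: 14 (S)-2-acetyl-3-methyl-4-methylene-3-(2-oxopropyl)cyclohexan-1-one
Conditions: PdCl2 (10 mol %), CuCl (1.0 equiv), O2 (1 atm), DMF/H2O 7:1, rt
Reagents that add atoms: water, O
Why: Wacker oxidation converts the monosubstituted terminal alkene into the methyl ketone (C7, C8) with Markovnikov selectivity, while the hindered 1,1-disubstituted C4=C18 should react much more slowly.

Step 7
Reactants: 14
Product: 15 bicyclic enedione (C1 and C7 ketones, Δ8, 4(18)-methylene, 5β-CH3, 9-CH3; drawn 10α-H, C10 epimerisable)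
Conditions: pyrrolidine (0.5 equiv), AcOH (0.5 equiv), toluene, 60 °C
Reagents that add atoms: none
Why: Robinson-type intramolecular aldol condensation through the C8 enamine of the methyl ketone onto the acetyl carbonyl C9 closes ring B (the only six-membered option) and dehydrates to the conjugated enone; the labile C10 centre is erased in step 9.

Step 8
Reactants: 15
Product: 16 1β-hydroxy-7-oxo-4(18),8-diene (drawn 10α-H; C1 and C10 epimers are carried on together)
Conditions: NaBH4 (0.35 equiv), MeOH/CH2Cl2 1:1, −78 °C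
Reagents that add atoms: none
Why: Chemoselective borohydride reduction of the saturated C1 ketone in the presence of the conjugated enone at low temperature; the C1 configuration is irrelevant because the oxygen is eliminated in step 9.

Step 9
Reactants: 16
Product: 18 (R)-dienone: 7-oxo-1(10),4(18),8-triene, via mesylate 17 (not isolated)
Conditions: MsCl, Et3N, CH2Cl2, 0 °C; then DBU, rt
Reagents that add atoms: none
Why: Mesylation followed by vinylogous E1cB (1,4-) elimination through the C10 dienolate should give the linear dienone from every C1/C10 stereoisomer, leaving C5 as the only stereocentre.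

Step 10
Reactants: 18; 19 (1,3-dioxolan-2-ylmethyl)magnesium bromide
Product: 23 enone: 7-oxo-1(10),4(18),8(17)-triene with 9α-(1,3-dioxolan-2-ylmethyl) and 9β-CH3, via magnesium enolate 20 (not isolated), via Mannich base 21 (not isolated), via ammonium iodide 22 (not isolated)
Conditions: Cu(OTf)2 (5 mol %), 1,3-bis(2,4,6-trimethylphenyl)imidazolinium chloride (7 mol %), 19 (1.5 equiv), Et2O, −30 °C; then N,N-dimethylmethyleneiminium iodide, CH2Cl2, −30 °C to rt; then MeI, rt; aq NaHCO3
Reagents that add atoms: N,N-dimethylmethyleneiminium iodide, C=[N+](C)C.[I-]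
Why: Copper–N-heterocyclic-carbene-catalysed conjugate addition of a Grignard reagent to a β,β-disubstituted cyclic dienone is the known 1,4-selective variant; attack anti to the axial C19 methyl (1,3-relationship) should set C9, and the regiodefined magnesium enolate is trapped in a Mannich reaction, with Hofmann-type elimination of the quaternised amine giving the α-methylene ketone.

Step 11
Reactants: 23
Product: 25 6α-hydroxy-1α,10α-epoxy-7-oxo-4(18),8(17)-diene (side-chain dioxolane retained), via siloxydiene 24 (not isolated)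
Conditions: LiN(SiMe3)2, Me3SiCl, THF, −78 °C; then mCPBA (2.1 equiv), NaHCO3, CH2Cl2, −20 to 0 °C; then Et3N·3HF, THF, 0 °C
Reagents that add atoms: mCPBA, O=C(OO)c1cccc(Cl)c1
Why: Rubottom oxidation of the 2-siloxydiene (C6 is the only enolisable position) and Prilezhaev epoxidation of the trisubstituted Δ1(10) alkene should both occur from the α face, anti to the C19 and C20 methyls, faster than attack on the hindered 1,1-disubstituted C4=C18 or the electron-poor C8=C17.

Step 12
Reactants: 25
Product: 26 6β-hydroxy-1α,10α-epoxy-7-oxo-4(18),8(17)-diene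
Conditions: DBU (0.2 equiv), CH2Cl2, 0 °C to rt
Reagents that add atoms: none
Why: Base-mediated α-ketol epimerisation through the enediol should give the equatorial, hydrogen-bonded 6β-alcohol, because the axial 6α-OH is syn-axial to the C10 epoxide oxygen and reprotonation at C6 occurs from the open α face.

Step 13
Reactants: 26
Product: 27 6β,7β-diol (1α,10α-epoxide, 4(18),8(17)-diene)
Conditions: i-Bu2AlH (3.5 equiv), CH2Cl2, −78 °C; aq Rochelle salt
Reagents that add atoms: none
Why: 1,2-Reduction of the α-methylene ketone by the aluminium hydride from the α face (the β face is shielded by the syn-axial C19 and C20 methyls) should give the 7β-alcohol cis to 6β-OH; the C7 configuration is inconsequential because C7 is reoxidised in step 25.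

Step 14
Reactants: 27
Product: 28 6β,7β-O-isopropylidene ketal of 27
Conditions: 2-methoxypropene (3 equiv), pyridinium p-toluenesulfonate (5 mol %), CH2Cl2, 0 °C
Reagents that add atoms: 2-methoxypropene, C=C(C)OC
Why: Kinetic ketalisation (transacetalisation) of the cis-diol gives the five-membered acetonide under conditions mild enough for the epoxide and the side-chain dioxolane.

Step 15
Reactants: 28
Product: 29 1α-hydroxy-10α-H trans-decalin (6β,7β-acetonide, 4(18),8(17)-diene, side-chain dioxolane)
Conditions: Cp2TiCl2 (2.5 equiv), Zn dust, THF, rt; then 28, 1,4-cyclohexadiene (10 equiv), rt; aq NaH2PO4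
Reagents that add atoms: none
Why: Reductive radical epoxide opening by Cp2TiCl (trivalent titanium) cleaves the C10–O bond to the tertiary radical while C1–O keeps its α configuration, and hydrogen-atom transfer from 1,4-cyclohexadiene to the α face (β shielded by C19 and C20) should set the 10α-H trans ring fusion.

Step 16
Reactants: 29; 30 tigloyl chloride
Product: 31 1α-tiglate of 29
Conditions: 30 (3 equiv), DMAP (0.5 equiv), pyridine, CH2Cl2, 40 °C
Reagents that add atoms: none
Why: DMAP-catalysed acylation of the only free, equatorial secondary alcohol installs the C1 tiglate.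

Step 17
Reactants: 31
Product: 32 C12 aldehyde (1α-tiglate, 6β,7β-acetonide)
Conditions: Et3SiOTf (2 equiv), 2,4,6-collidine (3 equiv), CH2Cl2, 0 °C; then H2O
Reagents that add atoms: water, O
Why: Silyl triflate/collidine acetal cleavage through a collidinium intermediate is selective for the aldehyde-derived dioxolane over the isopropylidene ketal and should leave the tiglate and the exocyclic alkenes untouched.

Step 18
Reactants: 33 but-3-ynoic acid
Product: 34 3-iodobut-3-enoic acid
Conditions: 57 % aq HI, 0 °C to rt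
Reagents that add atoms: hydrogen iodide, I
Why: Markovnikov hydroiodination of the terminal alkyne gives the 2-substituted vinyl iodide.

Step 19
Reactants: 34; 35 2-(trimethylsilyl)ethanol
Product: 36 2-(trimethylsilyl)ethyl 3-iodobut-3-enoate
Conditions: N,N′-dicyclohexylcarbodiimide, DMAP (5 mol %), CH2Cl2, 0 °C
Reagents that add atoms: none
Why: Steglich esterification at 0 °C with little DMAP should avoid isomerisation of the β,γ-unsaturated ester into conjugation.

Step 20
Reactants: 32; 36
Product: 37 (12R)-allylic alcohol with C13=C16H2 and the C14–C15 2-(trimethylsilyl)ethyl ester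
Conditions: CrCl2 (4 equiv), NiCl2 (2 mol %), chiral oxazoline–sulfonamide ligand (4.4 equiv), Et3N, THF, rt; aq ethylenediamine work-up
Reagents that add atoms: none
Why: Nozaki–Hiyama–Kishi coupling adds the alkenylchromium species chemoselectively to the aldehyde, and the chiral ligand on chromium (the enantiomer that delivers 12R is chosen) controls the new C12 centre.

Step 21
Reactants: 37
Product: 38 (12R,13S)-13,16-epoxy alcohol
Conditions: VO(acac)2 (5 mol %), t-BuOOH (1.5 equiv), CH2Cl2, 0 °C
Reagents that add atoms: tert-butyl hydroperoxide, CC(C)(C)OO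
Why: Vanadium-catalysed hydroxyl-directed epoxidation touches only the allylic-alcohol alkene and, for a 2-substituted allylic alcohol (A(1,2) strain), should give the erythro epoxy alcohol, which sets C13.

Step 22
Reactants: 38; 39 tiglic acid
Product: 40 (12S,13S)-12-tiglate epoxide
Conditions: 39 (3 equiv), PPh3 (3 equiv), diisopropyl azodicarboxylate (3 equiv), toluene, 0 °C to rt
Reagents that add atoms: none
Why: Mitsunobu esterification inverts C12 by SN2 displacement of the alkoxyphosphonium group, turning the erythro into the required threo relationship and installing the second tiglate in the same step.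

Step 23
Reactants: 40
Product: 42 13-hydroxy-15,16-olide bis-tiglate (6β,7β-acetonide), via carboxylate 41 (not isolated)
Conditions: Bu4NF (1.5 equiv), AcOH (1.5 equiv), THF, 0 °C to rt
Reagents that add atoms: none
Why: Fluoride-induced β-elimination cleaves the 2-(trimethylsilyl)ethyl ester, and the carboxylate opens the epoxide at the primary C16 (5-exo-tet) to close the lactone with C13 retained; the acetic acid buffer protonates the tertiary alkoxide before acyl migration can start.

Step 24
Reactants: 42
Product: 43 6β,7β-diol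
Conditions: AcOH/H2O 4:1, 40 °C
Reagents that add atoms: none
Why: Mild acid hydrolysis of the cis-fused acetonide should spare the tiglates, the lactone, the tertiary alcohol and the exocyclic alkenes.

Step 25
Reactants: 43
Product: 44 target, CNP0233387.2
Conditions: MnO2 (20 equiv), CH2Cl2, rt
Reagents that add atoms: none
Why: Manganese dioxide oxidises only the allylic C7 alcohol, which unveils the 6β-hydroxy-7-oxo-8(17)-ene unit last and under neutral conditions.

**Compound list**
1 | but-2-yn-1-ol | CC#CCO | starting material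
2 | (chloromethyl)(isopropoxy)dimethylsilane | CC(C)O[Si](C)(C)CCl | starting material
3 | allyl bromide | C=CCBr | starting material
4 | [(isopropoxydimethylsilyl)methyl]magnesium chloride | CC(C)O[Si](C)(C)C[Mg]Cl | intermediate
5 | cyclic alkenylmagnesium alkoxide (chelate) | CC1=C(C[Si](C)(C)OC(C)C)CO[Mg]1 | intermediate
6 | 2-[(isopropoxydimethylsilyl)methyl]-3-methylhexa-2,5-dien-1-ol, CH2OH cis to allyl | OC/C(C[Si](C)(C)OC(C)C)=C(/C)CC=C | intermediate
7 | (E)-4-methoxypent-3-en-2-one | CC(=O)/C=C(\C)OC | starting material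
8 | enol ether of 6 with pentane-2,4-dione | CC(=O)/C=C(\C)OC/C(C[Si](C)(C)OC(C)C)=C(/C)CC=C | intermediate
9 | (E)-4-[2-(hydroxymethyl)-3-methylhexa-2,5-dienyloxy]pent-3-en-2-one | CC(=O)/C=C(\C)OC/C(CO)=C(/C)CC=C | intermediate
10 | (E)-4-[2-(chloromethyl)-3-methylhexa-2,5-dienyloxy]pent-3-en-2-one | CC(=O)/C=C(\C)OC/C(CCl)=C(/C)CC=C | intermediate
11 | (S)-3-[2-(chloromethyl)-3-methylhexa-1,5-dien-3-yl]pentane-2,4-dione | C=C(CCl)[C@@](C)(CC=C)C(C(C)=O)C(C)=O | intermediate
12 | dilithium dianion of 11 | C=C(CCl)[C@@](C)(CC=C)C(C(=C)O[Li])=C(C)O[Li] | intermediate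
13 | (S)-2-acetyl-3-allyl-3-methyl-4-methylenecyclohexan-1-one | C=C1CCC(=O)C(C(C)=O)[C@]1(C)CC=C | intermediate
14 | (S)-2-acetyl-3-methyl-4-methylene-3-(2-oxopropyl)cyclohexan-1-one | C=C1CCC(=O)C(C(C)=O)[C@]1(C)CC(C)=O | intermediate
15 | bicyclic enedione, 1,7-dioxo-4(18),8-diene, 10α-H | C=C1CCC(=O)[C@@H]2[C@]1(C)CC(=O)C=C2C | intermediate
16 | 1β-hydroxy-7-oxo-4(18),8-diene | C=C1CC[C@@H](O)[C@@H]2[C@]1(C)CC(=O)C=C2C | intermediate
17 | 1-O-mesylate of 16 | C=C1CC[C@@H](OS(C)(=O)=O)[C@@H]2[C@]1(C)CC(=O)C=C2C | intermediate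
18 | (R)-dienone, 7-oxo-1(10),4(18),8-triene | C=C1CCC=C2[C@]1(C)CC(=O)C=C2C | intermediate
19 | (1,3-dioxolan-2-ylmethyl)magnesium bromide | Br[Mg]CC1OCCO1 | starting material
20 | bromomagnesium C7 enolate after 1,4-addition | C=C1CCC=C2[C@]1(C)CC(O[Mg]Br)=C[C@@]2(C)CC1OCCO1 | intermediate
21 | C8 Mannich base | C=C1CCC=C2[C@]1(C)CC(=O)C(CN(C)C)[C@@]2(C)CC1OCCO1 | intermediate
22 | trimethylammonium iodide of 21 | C=C1CCC=C2[C@]1(C)CC(=O)C(C[N+](C)(C)C)[C@@]2(C)CC1OCCO1.[I-] | intermediate
23 | enone, 7-oxo-1(10),4(18),8(17)-triene, 9α-(dioxolanylmethyl) | C=C1CCC=C2[C@]1(C)CC(=O)C(=C)[C@@]2(C)CC1OCCO1 | intermediate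
24 | 7-trimethylsiloxy-6,8(17)-diene | C=C1CCC=C2[C@]1(C)C=C(O[Si](C)(C)C)C(=C)[C@@]2(C)CC1OCCO1 | intermediate
25 | 6α-hydroxy-1α,10α-epoxy enone | C=C1CC[C@H]3[C@]2(O3)[C@]1(C)[C@@H](O)C(=O)C(=C)[C@@]2(C)CC1OCCO1 | intermediate
26 | 6β-hydroxy-1α,10α-epoxy enone | C=C1CC[C@H]3[C@]2(O3)[C@]1(C)[C@H](O)C(=O)C(=C)[C@@]2(C)CC1OCCO1 | intermediate
27 | 6β,7β-diol, 1α,10α-epoxide | C=C1CC[C@H]3[C@]2(O3)[C@]1(C)[C@H](O)[C@H](O)C(=C)[C@@]2(C)CC1OCCO1 | intermediate
28 | 6β,7β-acetonide, 1α,10α-epoxide | C=C1CC[C@H]3[C@]2(O3)[C@]1(C)[C@@H]4OC(C)(C)O[C@@H]4C(=C)[C@@]2(C)CC1OCCO1 | intermediate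
29 | 1α-alcohol, 10α-H, 6β,7β-acetonide | C=C1CC[C@H](O)[C@@H]2[C@]1(C)[C@@H]3OC(C)(C)O[C@@H]3C(=C)[C@@]2(C)CC1OCCO1 | intermediate
30 | tigloyl chloride, (E)-2-methylbut-2-enoyl chloride | ClC(=O)/C(C)=C/C | starting material
31 | 1α-tiglate, side-chain dioxolane | C=C1CC[C@H](OC(=O)/C(C)=C/C)[C@@H]2[C@]1(C)[C@@H]3OC(C)(C)O[C@@H]3C(=C)[C@@]2(C)CC1OCCO1 | intermediate
32 | C12 aldehyde | C=C1CC[C@H](OC(=O)/C(C)=C/C)[C@@H]2[C@]1(C)[C@@H]3OC(C)(C)O[C@@H]3C(=C)[C@@]2(C)CC=O | intermediate
33 | but-3-ynoic acid | C#CCC(=O)O | starting material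
34 | 3-iodobut-3-enoic acid | C=C(I)CC(=O)O | intermediate
35 | 2-(trimethylsilyl)ethanol | C[Si](C)(C)CCO | starting material
36 | 2-(trimethylsilyl)ethyl 3-iodobut-3-enoate | C=C(I)CC(=O)OCC[Si](C)(C)C | intermediate
37 | (12R)-allylic alcohol | C=C1CC[C@H](OC(=O)/C(C)=C/C)[C@@H]2[C@]1(C)[C@@H]3OC(C)(C)O[C@@H]3C(=C)[C@@]2(C)C[C@@H](O)C(=C)CC(=O)OCC[Si](C)(C)C | intermediate
38 | (12R,13S)-epoxy alcohol | C=C1CC[C@H](OC(=O)/C(C)=C/C)[C@@H]2[C@]1(C)[C@@H]3OC(C)(C)O[C@@H]3C(=C)[C@@]2(C)C[C@@H](O)[C@@]1(CO1)CC(=O)OCC[Si](C)(C)C | intermediate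
39 | tiglic acid, (E)-2-methylbut-2-enoic acid | OC(=O)/C(C)=C/C | starting material
40 | (12S,13S)-epoxy bis-tiglate | C=C1CC[C@H](OC(=O)/C(C)=C/C)[C@@H]2[C@]1(C)[C@@H]3OC(C)(C)O[C@@H]3C(=C)[C@@]2(C)C[C@H](OC(=O)/C(C)=C/C)[C@@]1(CO1)CC(=O)OCC[Si](C)(C)C | intermediate
41 | tetrabutylammonium carboxylate of 40 | C=C1CC[C@H](OC(=O)/C(C)=C/C)[C@@H]2[C@]1(C)[C@@H]3OC(C)(C)O[C@@H]3C(=C)[C@@]2(C)C[C@H](OC(=O)/C(C)=C/C)[C@@]1(CO1)CC(=O)[O-].CCCC[N+](CCCC)(CCCC)CCCC | intermediate
42 | lactone bis-tiglate, 6β,7β-acetonide | C=C1CC[C@H](OC(=O)/C(C)=C/C)[C@@H]2[C@]1(C)[C@@H]3OC(C)(C)O[C@@H]3C(=C)[C@@]2(C)C[C@H](OC(=O)/C(C)=C/C)[C@@]1(O)COC(=O)C1 | intermediate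
43 | 6β,7β-diol lactone bis-tiglate | C=C1CC[C@H](OC(=O)/C(C)=C/C)[C@@H]2[C@]1(C)[C@H](O)[C@H](O)C(=C)[C@@]2(C)C[C@H](OC(=O)/C(C)=C/C)[C@@]1(O)COC(=O)C1 | intermediate
44 | CNP0233387.2, (1S,5S,6S,9S,10S,12S,13S) | C=C1CC[C@H](OC(=O)/C(C)=C/C)[C@@H]2[C@]1(C)[C@H](O)C(=O)C(=C)[C@@]2(C)C[C@H](OC(=O)/C(C)=C/C)[C@@]1(O)COC(=O)C1 | target

**Step count and risks**
Total steps: 25. Longest linear sequence: 23 (steps 1–17 and 20–25; steps 18–19 make reagent 36).

Most likely to fail:

1. Step 5 (proposed new method). The catalysed rearrangement may be too slow at the tetrasubstituted allyl terminus, or may proceed with poor facial discrimination, so that C5 forms with low enantiomeric purity. Fallback, from 10 back to 13, using known chemistry: heat 10 in toluene at 110 °C (uncatalysed Claisen rearrangement) to racemic Claisen diketone, that is 11 together with its enantiomer (R)-3-[2-(chloromethyl)-3-methylhexa-1,5-dien-3-yl]pentane-2,4-dione F1. Add this solution to LiN(iPr)2 as before, through 12 and the enantiomeric dilithium dianion F2, to obtain 13 together with (R)-2-acetyl-3-allyl-3-methyl-4-methylenecyclohexan-1-one F3. Condense the racemate with (S)-1-phenylethylamine (toluene, cat. AcOH, removal of water) to the diastereomeric enaminones, the (3R)-enaminone F4 and the (3S)-enaminone F5, and separate them by crystallisation or chromatography. Hydrolysis of F4 (aq HCl, THF) returns 13.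

2. Step 10. The Grignard reagent may add in the 1,6-mode at C1 instead of the 1,4-mode at C9, or the hindered magnesium enolate may resist the Mannich trapping. Fallback, from 16 back to 23, avoiding the dienone:
   - Silylate the trans-fused 1β-alcohol 16 (TBSOTf, 2,6-lutidine) to the 1β-silyl ether enone F6, a simple β,β-disubstituted enone with no 1,6-pathway.
   - Add 19 with stoichiometric CuBr·SMe2 and Me3SiCl (attack anti to C19) to obtain the silyl enol ether F7.
   - Treat F7 with N,N-dimethylmethyleneiminium iodide to the Mannich base F8, quaternise with MeI to the ammonium iodide F9, and eliminate with NaHCO3 to the 1β-silyloxy α-methylene ketone F10.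
   - Desilylate with Bu4NF to the 1β-alcohol F11 and dehydrate with POCl3/pyridine (anti elimination of the axial 1β-OH with the axial 10α-H, Zaitsev) to reach 23.

3. Step 22. Displacement at the hindered C12 carbinol may be outrun by elimination or by attack of the activated alcohol on the neighbouring epoxide. Fallback, from 38 back to 40: oxidise 38 with 1,1,1-triacetoxy-1,1-dihydro-1,2-benziodoxol-3(1H)-one to the 13,16-epoxy C12 ketone F12. Reduce it under reagent control (Corey–Bakshi–Shibata reduction with the oxazaborolidine enantiomer that gives 12S, catecholborane) to the (12S,13S)-epoxy alcohol F13. Acylate F13 with tigloyl chloride 30 and DMAP, with retention, to 40.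

**Further compounds**
F1 | step 5 | (R)-3-[2-(chloromethyl)-3-methylhexa-1,5-dien-3-yl]pentane-2,4-dione | C=C(CCl)[C@](C)(CC=C)C(C(C)=O)C(C)=O
F2 | step 5 | dilithium dianion of F1 | C=C(CCl)[C@](C)(CC=C)C(C(=C)O[Li])=C(C)O[Li]
F3 | step 5 | (R)-2-acetyl-3-allyl-3-methyl-4-methylenecyclohexan-1-one | C=C1CCC(=O)C(C(C)=O)[C@@]1(C)CC=C
F4 | step 5 | enaminone of 13 with (S)-1-phenylethylamine | C=C1CCC(N[C@@H](C)c2ccccc2)=C(C(C)=O)[C@]1(C)CC=C
F5 | step 5 | enaminone of F3 with (S)-1-phenylethylamine | C=C1CCC(N[C@@H](C)c2ccccc2)=C(C(C)=O)[C@@]1(C)CC=C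
F6 | step 10 | 1β-(tert-butyldimethylsilyloxy)-7-oxo-4(18),8-diene | C=C1CC[C@@H](O[Si](C)(C)C(C)(C)C)[C@@H]2[C@]1(C)CC(=O)C=C2C
F7 | step 10 | C7 trimethylsilyl enol ether after conjugate addition | C=C1CC[C@@H](O[Si](C)(C)C(C)(C)C)[C@@H]2[C@]1(C)CC(O[Si](C)(C)C)=C[C@@]2(C)CC1OCCO1
F8 | step 10 | C8 Mannich base, 1β-silyl ether | C=C1CC[C@@H](O[Si](C)(C)C(C)(C)C)[C@@H]2[C@]1(C)CC(=O)C(CN(C)C)[C@@]2(C)CC1OCCO1
F9 | step 10 | trimethylammonium iodide of F8 | C=C1CC[C@@H](O[Si](C)(C)C(C)(C)C)[C@@H]2[C@]1(C)CC(=O)C(C[N+](C)(C)C)[C@@]2(C)CC1OCCO1.[I-]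
F10 | step 10 | 1β-silyloxy-7-oxo-4(18),8(17)-diene | C=C1CC[C@@H](O[Si](C)(C)C(C)(C)C)[C@@H]2[C@]1(C)CC(=O)C(=C)[C@@]2(C)CC1OCCO1
F11 | step 10 | 1β-hydroxy-7-oxo-4(18),8(17)-diene | C=C1CC[C@@H](O)[C@@H]2[C@]1(C)CC(=O)C(=C)[C@@]2(C)CC1OCCO1
F12 | step 22 | 13,16-epoxy C12 ketone | C=C1CC[C@H](OC(=O)/C(C)=C/C)[C@@H]2[C@]1(C)[C@@H]3OC(C)(C)O[C@@H]3C(=C)[C@@]2(C)CC(=O)[C@@]1(CO1)CC(=O)OCC[Si](C)(C)C
F13 | step 22 | (12S,13S)-epoxy alcohol | C=C1CC[C@H](OC(=O)/C(C)=C/C)[C@@H]2[C@]1(C)[C@@H]3OC(C)(C)O[C@@H]3C(=C)[C@@]2(C)C[C@H](O)[C@@]1(CO1)CC(=O)OCC[Si](C)(C)C
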